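**Plan**
- Retrosynthesis: cut the Si–O bond at the C1' carbinol, then C3a–C4 and C6–C7 together (this removes C4–C5–C6 as 2-methyl-2-prenylmalonyl dichloride), then C7a=C7 (lactone carbonyl plus ketone α-carbon), then the γ-lactone back to an epoxy ester and nerol.
- Feature used: the carbocycle (C3a, C4, C5, C6, C7, C7a) is a malonyl unit C4–C5–C6 bridging C3a and C7, the two carbons flanking C7a of the dihydrofuran ring (O1, C2, C3, C3a, C7a). In a 2-alkylidenetetrahydrofuran both are enol-ether β-carbons, and O1–C7a is already in place.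
- Forward: nerol → epoxide → two-carbon homologation → γ-lactone (O1–C2 by epoxide opening) → Claisen acylation and cyclodehydration to the alkylidenetetrahydrofuran (heterocycle first) → double C-acylation closes the carbocycle → desilylation.
- Stereochemistry: C1' and C2 come from the Katsuki–Sharpless epoxidation of nerol (C1' retained, C2 inverted in the lactonisation). C5 and C7 arise in the key step: C7 relative to C5 through the ring-closing transition state. The pair is not biased relative to C2/C1', so the (5S,7S) isomer has to be separated from its (5R,7R) diastereomer.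

Key step: step 11

Remark: locants O1–C7a and C1' follow the benzofuran numbering of the target 23 throughout.
Remark: the (2S,1'S) pair is the threo relationship, which an epoxide route reaches by anti opening of the cis (Z-derived) epoxide; nerol is therefore the terpene starting material.
Assumption: 15 may form as an E/Z mixture; the (E) isomer is drawn, and both isomers give the same dienol ether 20.

Step 1
Reactants: 1 nerol, (2Z)-3,7-dimethylocta-2,6-dien-1-ol
Product: 2 [(2R,3S)-3-methyl-3-(4-methylpent-3-en-1-yl)oxiran-2-yl]methanol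
Conditions: Ti(OiPr)4 (cat.), D-(−)-diisopropyl tartrate (cat.), t-BuOOH, 4 Å MS, CH2Cl2, −20 °C
Reagents that add atoms: tert-butyl hydroperoxide, CC(C)(C)OO
Why: Katsuki–Sharpless asymmetric epoxidation is directed by the allylic hydroxyl, so only the 2,3-alkene reacts, and with the D-(−)-tartrate ligand oxygen is delivered to the face that gives the (2R,3S)-epoxide, which fixes C1' (as C3) and places the oxygen from which C2 is later set by inversion.

Step 2
Reactants: 2 [(2R,3S)-3-methyl-3-(4-methylpent-3-en-1-yl)oxiran-2-yl]methanol; 3 ethyl (triphenylphosphoranylidene)acetate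
Product: 5 ethyl (2E)-3-[(2R,3S)-3-methyl-3-(4-methylpent-3-en-1-yl)oxiran-2-yl]prop-2-enoate, via epoxy aldehyde 4 (not isolated)
Conditions: TEMPO (cat.), PhI(OAc)2, CH2Cl2, rt; then 3, rt
Reagents that add atoms: none
Why: TEMPO/PhI(OAc)2 oxidation stops at the epoxy aldehyde 4, which is trapped in the same flask by the stabilised ylide in an (E)-selective Wittig olefination, so the labile aldehyde is never isolated and neither stereocentre is touched.

Step 3
Reactants: 5 ethyl (2E)-3-[(2R,3S)-3-methyl-3-(4-methylpent-3-en-1-yl)oxiran-2-yl]prop-2-enoate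
Product: 6 ethyl 3-[(2R,3S)-3-methyl-3-(4-methylpent-3-en-1-yl)oxiran-2-yl]propanoate
Conditions: 2-nitrobenzenesulfonylhydrazide, Et3N, CH2Cl2, rt
Reagents that add atoms: none
Why: Diimide reduction (concerted syn transfer of H2) is much faster for the disubstituted conjugated alkene than for the trisubstituted one and, unlike catalytic hydrogenation, does not open the allylic epoxide.

Step 4
Reactants: 6 ethyl 3-[(2R,3S)-3-methyl-3-(4-methylpent-3-en-1-yl)oxiran-2-yl]propanoate
Product: 9 (5S)-5-[(2S)-2-hydroxy-6-methylhept-5-en-2-yl]oxolan-2-one, via lithium epoxy carboxylate 7 (not isolated), via dihydroxy acid 8 (not isolated)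
Conditions: LiOH, THF/H2O, rt then 60 °C; 1 M HCl to pH 3, 0 °C; PPTS (cat.), CH2Cl2, rt
Reagents that add atoms: lithium hydroxide, [Li+].[OH-]
Why: Saponification gives carboxylate 7, which under purely basic SN2 conditions can attack only the secondary epoxide carbon (5-exo-tet epoxide opening with inversion at C2, C1'–O retained), and acidification closes the γ-lactone on the secondary hydroxyl of 8 (lactonisation), so anti opening of the cis epoxide sets the threo (S,S) pair.

Step 5
Reactants: 9 (5S)-5-[(2S)-2-hydroxy-6-methylhept-5-en-2-yl]oxolan-2-one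
Product: 10 (5S)-5-[(2S)-6-methyl-2-[(triethylsilyl)oxy]hept-5-en-2-yl]oxolan-2-one
Conditions: TESOTf, 2,6-lutidine, CH2Cl2, −78 to 0 °C
Reagents that add atoms: triethylsilyl trifluoromethanesulfonate, CC[Si](CC)(CC)OS(=O)(=O)C(F)(F)F
Why: Silylation with a silyl triflate and 2,6-lutidine is the standard way to cap a hindered tertiary alcohol, and the triethylsilyl ether tolerates the enolate, mild-acid and soft-enolisation steps that follow while remaining removable with fluoride.

Step 6
Reactants: 11 3-methylbutan-2-one; 12 1-bromo-3-methylbut-2-ene (prenyl bromide)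
Product: 13 2,7-dimethyloct-6-en-3-one
Conditions: LDA, THF, −78 °C; then 12, −78 to 0 °C
Reagents that add atoms: none
Why: Kinetic deprotonation with LDA takes the methyl rather than the methine hydrogen, and the lithium enolate is alkylated by the reactive allylic bromide at its primary carbon (kinetic enolate alkylation).

Step 7
Reactants: 10 (5S)-5-[(2S)-6-methyl-2-[(triethylsilyl)oxy]hept-5-en-2-yl]oxolan-2-one; 13 2,7-dimethyloct-6-en-3-one
Product: 15 (E)-2,7-dimethyl-4-[(5S)-5-[(2S)-6-methyl-2-[(triethylsilyl)oxy]hept-5-en-2-yl]oxolan-2-ylidene]oct-6-en-3-one, via hydroxy diketone 14 (not isolated)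
Conditions: 13 (2.3 equiv), LDA (2.2 equiv), THF, −78 °C; then 10, −78 to −20 °C; AcOH; PPTS (cat.), 4 Å MS, PhMe, 50 °C
Reagents that add atoms: none
Why: LDA deprotonates 13 at the less substituted α-CH2, the enolate adds to the lactone carbonyl (crossed Claisen acylation, the second equivalent of enolate taking up the acidic diketone proton), and under mild acid the δ-hydroxyl of 14 closes on the former lactone carbonyl and water is lost towards the conjugated side (cyclodehydration to the vinylogous ester) without breaking the C2–O bond, so C2 and C1' are unchanged.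

Step 8
Reactants: 16 diethyl methylmalonate; 12 1-bromo-3-methylbut-2-ene (prenyl bromide)
Product: 17 diethyl 2-methyl-2-(3-methylbut-2-en-1-yl)propanedioate
Conditions: NaH, THF, 0 °C; then 12, 0 °C to rt
Reagents that add atoms: none
Why: Malonic ester alkylation: the sodium enolate of the methylmalonate displaces bromide from the primary allylic carbon (SN2) and forms the quaternary carbon that becomes C5.

Step 9
Reactants: 17 diethyl 2-methyl-2-(3-methylbut-2-en-1-yl)propanedioate
Product: 18 dipotassium 2-methyl-2-(3-methylbut-2-en-1-yl)propanedioate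
Conditions: KOH (2.05 equiv), EtOH/H2O, reflux; evaporate, dry (PhMe azeotrope, vacuum)
Reagents that add atoms: potassium hydroxide, [K+].[OH-]
Why: Saponification of both ester groups, with the product kept as its dipotassium salt so that the free diacid, which could lactonise onto the prenyl alkene or decarboxylate, is never handled.

Step 10
Reactants: 18 dipotassium 2-methyl-2-(3-methylbut-2-en-1-yl)propanedioate
Product: 19 2-methyl-2-(3-methylbut-2-en-1-yl)propanedioyl dichloride
Conditions: (COCl)2 (2.5 equiv), DMF (cat.), hexane/CH2Cl2, 0 °C to rt; filter, distil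
Reagents that add atoms: oxalyl chloride, ClC(=O)C(Cl)=O
Why: Carboxylate salts are converted into acid chlorides by oxalyl chloride with DMF catalysis (Vilsmeier-type activation) with only KCl, CO and CO2 as by-products, so no HCl is present to add to the prenyl alkene, and the quaternary α-carbon excludes ketene formation.

Step 11
Reactants: 15 (E)-2,7-dimethyl-4-[(5S)-5-[(2S)-6-methyl-2-[(triethylsilyl)oxy]hept-5-en-2-yl]oxolan-2-ylidene]oct-6-en-3-one; 19 2-methyl-2-(3-methylbut-2-en-1-yl)propanedioyl dichloride
Product: 22 (2S,5S,7S)-5-methyl-5,7-bis(3-methylbut-2-en-1-yl)-2-[(2S)-6-methyl-2-[(triethylsilyl)oxy]hept-5-en-2-yl]-7-(2-methylpropanoyl)-2,3-dihydro-1-benzofuran-4,6(5H,7H)-dione, via silyl dienol ether 20 (not isolated), via acyl chloride 21 (not isolated)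
Conditions: TMSOTf (2.3 equiv), Et3N (3 equiv), CH2Cl2, −78 to 0 °C; then 19 (1.1 equiv), slow addition, 0.01 M, −78 °C to rt; aq NaHCO3; chromatography
Reagents that add atoms: none
Why: Proposed new method: soft enolisation (TMSOTf/Et3N) removes a ring hydrogen at C3a of 15 to give the 2-alkoxy-4-silyloxydiene 20, whose cyclic enol ether carbon C3a attacks one acyl chloride group of 19 (Mukaiyama-type C-acylation, C3a–C4), and after re-silylation to 21 the silyl enol ether carbon C7 attacks the second one (C6–C7), each acylation being made irreversible by loss of chloride as Me3SiCl. The closest known reaction types are the Effenberger cyclisation of enol ethers with malonyl dichloride and the terminal C-acylation and [3+3] cyclisations of 1,3-bis(silyloxy)dienes, neither of which has been shown with a 2,2-disubstituted malonyl dichloride that creates an acyl-bearing quaternary carbon. The carbocycle closes in a 6-(enolexo)-exo-trig mode, and since O-acylation at the isobutyryl oxygen would need an eight-membered ring and O1 is already an ether, only carbon can close it. C5 becomes stereogenic when C3a takes one of the two enantiotopic acyl chloride groups of 19, a choice on which the remote C2 centre has little influence, so both C5 epimers of 21 are expected. C7 is set relative to C5 in the ring closure, where the bulky silyloxyalkylidene arm (the future isobutyryl group) should turn away from the pseudoaxial C5 substituent, which for the smaller methyl group places isobutyryl cis to the C5 prenyl group as required; the (5S,7S) isomer 22 is therefore expected together with its (5R,7R) diastereomer and is separated from it by chromatography, the fixed C2/C1' centres making all isomers diastereomers. The step needs C- over O-acylation and enolisation at C3a rather than at the isopropyl methine, which the soft silyl dienol ether, the lack of a ketene pathway for 19, the less hindered ring hydrogens and high dilution in the second stage should secure.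

Step 12
Reactants: 22 (2S,5S,7S)-5-methyl-5,7-bis(3-methylbut-2-en-1-yl)-2-[(2S)-6-methyl-2-[(triethylsilyl)oxy]hept-5-en-2-yl]-7-(2-methylpropanoyl)-2,3-dihydro-1-benzofuran-4,6(5H,7H)-dione
Product: 23 (2S,5S,7S)-2-[(2S)-2-hydroxy-6-methylhept-5-en-2-yl]-5-methyl-5,7-bis(3-methylbut-2-en-1-yl)-7-(2-methylpropanoyl)-2,3-dihydro-1-benzofuran-4,6(5H,7H)-dione
Conditions: HF·pyridine, pyridine, THF, 0 °C to rt
Reagents that add atoms: none
Why: Fluoride-induced cleavage of the Si–O bond (desilylation) with pyridine-buffered HF·pyridine is non-basic, so the non-enolisable β-triketone at C7 is not exposed to a retro-Claisen cleavage and no stereocentre is affected.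

**Compound list**
1 | nerol, (2Z)-3,7-dimethylocta-2,6-dien-1-ol | CC(C)=CCC/C(C)=C\CO | starting material
2 | [(2R,3S)-3-methyl-3-(4-methylpent-3-en-1-yl)oxiran-2-yl]methanol | CC(C)=CCC[C@]1(C)O[C@@H]1CO | intermediate
3 | ethyl (triphenylphosphoranylidene)acetate | CCOC(=O)C=P(c1ccccc1)(c1ccccc1)c1ccccc1 | starting material
4 | (2S,3S)-3-methyl-3-(4-methylpent-3-en-1-yl)oxirane-2-carbaldehyde | CC(C)=CCC[C@]1(C)O[C@@H]1C=O | intermediate
5 | ethyl (2E)-3-[(2R,3S)-3-methyl-3-(4-methylpent-3-en-1-yl)oxiran-2-yl]prop-2-enoate | CC(C)=CCC[C@]1(C)O[C@@H]1/C=C/C(=O)OCC | intermediate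
6 | ethyl 3-[(2R,3S)-3-methyl-3-(4-methylpent-3-en-1-yl)oxiran-2-yl]propanoate | CC(C)=CCC[C@]1(C)O[C@@H]1CCC(=O)OCC | intermediate
7 | lithium 3-[(2R,3S)-3-methyl-3-(4-methylpent-3-en-1-yl)oxiran-2-yl]propanoate | [Li+].CC(C)=CCC[C@]1(C)O[C@@H]1CCC([O-])=O | intermediate
8 | (4S,5S)-4,5-dihydroxy-5,9-dimethyldec-8-enoic acid | CC(C)=CCC[C@](C)(O)[C@@H](O)CCC(O)=O | intermediate
9 | (5S)-5-[(2S)-2-hydroxy-6-methylhept-5-en-2-yl]oxolan-2-one | CC(C)=CCC[C@](C)(O)[C@@H]1CCC(=O)O1 | intermediate
10 | (5S)-5-[(2S)-6-methyl-2-[(triethylsilyl)oxy]hept-5-en-2-yl]oxolan-2-one | CC(C)=CCC[C@](C)(O[Si](CC)(CC)CC)[C@@H]1CCC(=O)O1 | intermediate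
11 | 3-methylbutan-2-one | CC(C)C(C)=O | starting material
12 | 1-bromo-3-methylbut-2-ene (prenyl bromide) | CC(C)=CCBr | starting material
13 | 2,7-dimethyloct-6-en-3-one | CC(C)C(=O)CCC=C(C)C | intermediate
14 | (8S,9S)-8-hydroxy-2,9,13-trimethyl-4-(3-methylbut-2-en-1-yl)-9-[(triethylsilyl)oxy]tetradec-12-ene-3,5-dione (C4 epimers, in equilibrium with its cyclic hemiketal) | CC(C)=CCC[C@](C)(O[Si](CC)(CC)CC)[C@@H](O)CCC(=O)C(CC=C(C)C)C(=O)C(C)C | intermediate
15 | (E)-2,7-dimethyl-4-[(5S)-5-[(2S)-6-methyl-2-[(triethylsilyl)oxy]hept-5-en-2-yl]oxolan-2-ylidene]oct-6-en-3-one (ring oxygen trans to the isobutyryl carbonyl) | CC(C)=CCC[C@](C)(O[Si](CC)(CC)CC)[C@@H]1CC/C(O1)=C(/CC=C(C)C)C(=O)C(C)C | intermediate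
16 | diethyl methylmalonate | CCOC(=O)C(C)C(=O)OCC | starting material
17 | diethyl 2-methyl-2-(3-methylbut-2-en-1-yl)propanedioate | CCOC(=O)C(C)(CC=C(C)C)C(=O)OCC | intermediate
18 | dipotassium 2-methyl-2-(3-methylbut-2-en-1-yl)propanedioate | [K+].[K+].CC(C)=CCC(C)(C([O-])=O)C([O-])=O | intermediate
19 | 2-methyl-2-(3-methylbut-2-en-1-yl)propanedioyl dichloride | CC(C)=CCC(C)(C(Cl)=O)C(Cl)=O | intermediate
20 | triethyl{[(2S)-2-[(2S)-5-[2,7-dimethyl-3-[(trimethylsilyl)oxy]octa-3,6-dien-4-yl]-2,3-dihydrofuran-2-yl]-6-methylhept-5-en-2-yl]oxy}silane (enol ether geometry not defined) | CC(C)=CCC[C@](C)(O[Si](CC)(CC)CC)[C@@H]1CC=C(O1)C(CC=C(C)C)=C(O[Si](C)(C)C)C(C)C | intermediate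
21 | 3-[(5S)-2-[2,7-dimethyl-3-[(trimethylsilyl)oxy]octa-3,6-dien-4-yl]-5-[(2S)-6-methyl-2-[(triethylsilyl)oxy]hept-5-en-2-yl]-4,5-dihydrofuran-3-yl]-2-methyl-2-(3-methylbut-2-en-1-yl)-3-oxopropanoyl chloride (both epimers at the quaternary carbon) | CC(C)=CCC[C@](C)(O[Si](CC)(CC)CC)[C@@H]1CC(C(=O)C(C)(CC=C(C)C)C(Cl)=O)=C(O1)C(CC=C(C)C)=C(O[Si](C)(C)C)C(C)C | intermediate
22 | (2S,5S,7S)-5-methyl-5,7-bis(3-methylbut-2-en-1-yl)-2-[(2S)-6-methyl-2-[(triethylsilyl)oxy]hept-5-en-2-yl]-7-(2-methylpropanoyl)-2,3-dihydro-1-benzofuran-4,6(5H,7H)-dione | CC(C)=CCC[C@](C)(O[Si](CC)(CC)CC)[C@@H]1CC2=C(O1)[C@@](CC=C(C)C)(C(=O)C(C)C)C(=O)[C@@](C)(CC=C(C)C)C2=O | intermediate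
23 | (2S,5S,7S)-2-[(2S)-2-hydroxy-6-methylhept-5-en-2-yl]-5-methyl-5,7-bis(3-methylbut-2-en-1-yl)-7-(2-methylpropanoyl)-2,3-dihydro-1-benzofuran-4,6(5H,7H)-dione | CC(C)=CCC[C@](C)(O)[C@@H]1CC2=C(O1)[C@@](CC=C(C)C)(C(=O)C(C)C)C(=O)[C@@](C)(CC=C(C)C)C2=O | target

**Step count**
Total: 12 steps. Longest linear sequence: 8 steps (steps 1, 2, 3, 4, 5, 7, 11, 12).

**Steps most likely to fail**

1. Step 11. Intermolecular acylation may lead to oligomers faster than the hindered, quaternary-centre-forming ring closure. Silylation may be diverted by enolisation at the isopropyl methine. Facial selection at C5/C7 may be poor.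
   Fallback: the two C-acylations are run as separate, individually known operations. It sets out from 19 and 15.
   - 19 is treated with one equivalent of pentafluorophenol and pyridine to give the mixed acid chloride/active ester pentafluorophenyl 2-(chlorocarbonyl)-2,5-dimethylhex-4-enoate F1 (racemic).
   - Silyl dienol ether 20, made from 15 as in step 11, is C-acylated at C3a by the acid chloride end of F1 (Mukaiyama-type acylation of a silyl dienol ether at its terminal carbon). Aqueous work-up gives the 3-acyl-4,5-dihydrofuran pentafluorophenyl 3-[(5S)-2-(2,7-dimethyl-3-oxooct-6-en-4-yl)-5-[(2S)-6-methyl-2-[(triethylsilyl)oxy]hept-5-en-2-yl]-4,5-dihydrofuran-3-yl]-2-methyl-2-(3-methylbut-2-en-1-yl)-3-oxopropanoate F2, whose C5 epimers can be separated.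
   - Soft enolisation of F2 (MgBr2·OEt2, iPr2NEt, CH2Cl2) lets C7 attack the aryl ester in an intramolecular Claisen-type acylation. Pentafluorophenoxide is too weak a nucleophile to reopen the trione. The route is rejoined at 22.

2. Step 7. Proton transfer from the lactone α-CH2 to the hindered, strongly basic enolate (enolisation of 10 instead of addition) may stall the conversion.
   Fallback: it sets out from 10 and 11 and changes the order of acylation and prenylation.
   - The unhindered kinetic lithium enolate of 11 (LDA, THF, −78 °C) is acylated by lactone 10. A neutral work-up gives the unbranched hydroxy diketone (8S,9S)-8-hydroxy-2,9,13-trimethyl-9-[(triethylsilyl)oxy]tetradec-12-ene-3,5-dione F3, kept away from acid.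
   - C-alkylation of its central carbon with 12 (K2CO3, acetone) leads back to 14, which is dehydrated to 15 with PPTS as in step 7.

3. Step 4. Epoxide opening under base may be incomplete. Acid-promoted attack at the tertiary carbon (6-endo) followed by translactonisation would then give the enantiomeric threo lactone and erode the optical purity at C2/C1'.
   Fallback: it sets out from 6 and does without the lactone.
   - Crossed Claisen condensation of 6 with the lithium enolate of 13 gives the epoxy diketone 6-methyl-4-(3-methylbut-2-en-1-yl)-1-[(2R,3S)-3-methyl-3-(4-methylpent-3-en-1-yl)oxiran-2-yl]heptane-3,5-dione F4.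
   - With DBU in MeCN the enolate oxygen opens the epoxide at the secondary carbon (5-exo-tet, SN2 inversion, no acid present). This forms O1–C2 and gives the hydroxy alkylidenetetrahydrofuran (E)-4-[(5S)-5-[(2S)-2-hydroxy-6-methylhept-5-en-2-yl]oxolan-2-ylidene]-2,7-dimethyloct-6-en-3-one F5.
   - Silylation (TESOTf, 2,6-lutidine) rejoins the route at 15.

Further compounds
F1 | step 11 | pentafluorophenyl 2-(chlorocarbonyl)-2,5-dimethylhex-4-enoate (racemic) | CC(C)=CCC(C)(C(Cl)=O)C(=O)Oc1c(F)c(F)c(F)c(F)c1F
F2 | step 11 | pentafluorophenyl 3-[(5S)-2-(2,7-dimethyl-3-oxooct-6-en-4-yl)-5-[(2S)-6-methyl-2-[(triethylsilyl)oxy]hept-5-en-2-yl]-4,5-dihydrofuran-3-yl]-2-methyl-2-(3-methylbut-2-en-1-yl)-3-oxopropanoate | CC(C)=CCC[C@](C)(O[Si](CC)(CC)CC)[C@@H]1CC(C(=O)C(C)(CC=C(C)C)C(=O)Oc2c(F)c(F)c(F)c(F)c2F)=C(O1)C(CC=C(C)C)C(=O)C(C)C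
F3 | step 7 | (8S,9S)-8-hydroxy-2,9,13-trimethyl-9-[(triethylsilyl)oxy]tetradec-12-ene-3,5-dione | CC(C)=CCC[C@](C)(O[Si](CC)(CC)CC)[C@@H](O)CCC(=O)CC(=O)C(C)C
F4 | step 4 | 6-methyl-4-(3-methylbut-2-en-1-yl)-1-[(2R,3S)-3-methyl-3-(4-methylpent-3-en-1-yl)oxiran-2-yl]heptane-3,5-dione | CC(C)=CCC[C@]1(C)O[C@@H]1CCC(=O)C(CC=C(C)C)C(=O)C(C)C
F5 | step 4 | (E)-4-[(5S)-5-[(2S)-2-hydroxy-6-methylhept-5-en-2-yl]oxolan-2-ylidene]-2,7-dimethyloct-6-en-3-one | CC(C)=CCC[C@](C)(O)[C@@H]1CC/C(O1)=C(/CC=C(C)C)C(=O)C(C)C
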